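**Retrosynthetic overview**
- The target is a (3R)-isoflavan. Ring C is opened at O1–C2 (Mitsunobu etherification of a C2 primary alcohol by the ring A phenol), and C2 is taken back to a C3–boron bond (Matteson homologation, then oxidation).
- The strategy rests on the C3–C4 unit: two carbons carrying ring B (C1') and the C2 site on C3 and ring A (C4a) on C4, that is, a vinyl group arylated at both carbons. It is cut at C3–C1' and C4–C4a into a ring B pinacol boronate, vinyllithium and a ring A aryl triflate, joined in one enantioselective Pd-catalysed conjunctive coupling that sets C3.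
- Ring B boronate: resorcinol, C2 prenylation by directed lithiation, pyran annulation with 3-methylbut-2-enal, C6 bromination, silylation, Miyaura borylation. Ring A triflate: 2,4-dihydroxybenzaldehyde, protection, Dakin oxidation, triflation.
- Ring order: both benzene rings are bought; the dimethylpyran ring on ring B is closed first (step 4), ring C last (step 17).

Key step: step 13

Remark on the chemistry: vinyllithium is made halide-free from tetravinylstannane because lithium halides retard couplings of aryl triflates. The ferrocenyl ligand antipode written in step 13 is a working assignment for the (R)-boronate; the sense of induction is to be checked on a test scale (oxidation to the carbinol, chiral HPLC against the product of the antipodal ligand) and the antipode used if needed.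

**Route**

Step 1
Reactants: 1 resorcinol
Product: 2 1,3-bis(methoxymethoxy)benzene
Conditions: MOMCl (2.5 equiv), i-Pr2NEt (3 equiv), CH2Cl2, 0 °C to rt
Reagents that add atoms: chloromethyl methyl ether, COCCl
Why: O-alkylation of both phenols with the α-chloro ether (acetal protection) gives the bis-acetal whose two oxygen groups together direct the later lithiation to C2.

Step 2
Reactants: 2 1,3-bis(methoxymethoxy)benzene; 3 1-bromo-3-methylbut-2-ene (prenyl bromide)
Product: 5 1,3-bis(methoxymethoxy)-2-(3-methylbut-2-en-1-yl)benzene, via 2-lithio-1,3-bis(methoxymethoxy)benzene 4 (not isolated)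
Conditions: n-BuLi (1.1 equiv), THF, 0 °C to rt; then 3 (1.2 equiv), −78 °C to rt
Reagents that add atoms: none
Why: Directed ortho-metalation removes the proton flanked by both acetal oxygens and the aryllithium is alkylated at the primary carbon of the allylic bromide (SN2), which avoids the O- versus C- and C2 versus C4 ambiguity of direct phenol prenylation.

Step 3
Reactants: 5 1,3-bis(methoxymethoxy)-2-(3-methylbut-2-en-1-yl)benzene
Product: 6 2-(3-methylbut-2-en-1-yl)benzene-1,3-diol
Conditions: p-TsOH·H2O (0.2 equiv), MeOH, rt to 40 °C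
Reagents that add atoms: none
Why: Acid-catalysed acetal exchange with methanol should free both phenols, and the low acid loading and temperature are chosen to keep the prenyl alkene from cyclising onto an ortho hydroxyl.

Step 4
Reactants: 6 2-(3-methylbut-2-en-1-yl)benzene-1,3-diol; 7 3-methylbut-2-enal
Product: 8 2,2-dimethyl-8-(3-methylbut-2-en-1-yl)-2H-chromen-7-ol
Conditions: 7 (1.1 equiv, slow addition), ethylenediammonium diacetate (10 mol%), toluene, 110 °C
Reagents that add atoms: none
Why: Formal [3+3] chromene annulation, in which iminium-mediated condensation of the enal at C4 of the resorcinol (C2 is blocked, C4 and C6 are equivalent) and oxa-6π-electrocyclisation of the resulting dienone close the dimethylpyran ring.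

Step 5
Reactants: 8 2,2-dimethyl-8-(3-methylbut-2-en-1-yl)-2H-chromen-7-ol
Product: 9 6-bromo-2,2-dimethyl-8-(3-methylbut-2-en-1-yl)-2H-chromen-7-ol
Conditions: NBS (1.0 equiv), i-Pr2NH (10 mol%), CH2Cl2, −78 to −20 °C, dark
Reagents that add atoms: N-bromosuccinimide, O=C1CCC(=O)N1Br
Why: Amine-mediated ortho-bromination of a phenol (electrophilic aromatic substitution) at C6, the only ring position ortho to the free hydroxyl and para to the pyran oxygen, should outrun attack on either alkene at low temperature.

Step 6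
Reactants: 9 6-bromo-2,2-dimethyl-8-(3-methylbut-2-en-1-yl)-2H-chromen-7-ol
Product: 10 tert-butyl{[6-bromo-2,2-dimethyl-8-(3-methylbut-2-en-1-yl)-2H-chromen-7-yl]oxy}dimethylsilane
Conditions: TBSOTf (1.3 equiv), 2,6-lutidine (2 equiv), CH2Cl2, 0 °C to rt
Reagents that add atoms: tert-butyldimethylsilyl trifluoromethanesulfonate, CC(C)(C)[Si](C)(C)OS(=O)(=O)C(F)(F)F
Why: Silylation with the silyl triflate is reactive enough for a phenol flanked by bromine and the prenyl group, and the hindered aryl silyl ether formed is robust toward the later basic and mildly acidic steps.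

Step 7
Reactants: 10 tert-butyl{[6-bromo-2,2-dimethyl-8-(3-methylbut-2-en-1-yl)-2H-chromen-7-yl]oxy}dimethylsilane
Product: 11 tert-butyldimethyl{[2,2-dimethyl-8-(3-methylbut-2-en-1-yl)-6-(4,4,5,5-tetramethyl-1,3,2-dioxaborolan-2-yl)-2H-chromen-7-yl]oxy}silane
Conditions: B2pin2 (1.5 equiv), Pd(dppf)Cl2·CH2Cl2 (5 mol%), KOAc (3 equiv), 1,4-dioxane, 90 °C
Reagents that add atoms: bis(pinacolato)diboron, CC1(C)OB(OC1(C)C)B1OC(C)(C)C(C)(C)O1
Why: Miyaura borylation (oxidative addition of zerovalent palladium into C–Br, acetate-assisted transmetallation with the diboron, reductive elimination) installs boron without an ortho-silyloxy aryllithium, which would be prone to silyl migration from oxygen to carbon.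

Step 8
Reactants: 12 2,4-dihydroxybenzaldehyde
Product: 13 2-hydroxy-4-[(triisopropylsilyl)oxy]benzaldehyde
Conditions: TIPSCl (1.05 equiv), imidazole (2 equiv), CH2Cl2, 0 °C to rt
Reagents that add atoms: chlorotriisopropylsilane, CC(C)[Si](Cl)(C(C)C)C(C)C
Why: Selective silylation of the 4-hydroxyl, because the 2-hydroxyl is hydrogen-bonded to the aldehyde and more hindered; the triisopropylsilyl ether is chosen for its stability to the base used in step 10.

Step 9
Reactants: 13 2-hydroxy-4-[(triisopropylsilyl)oxy]benzaldehyde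
Product: 14 2-(methoxymethoxy)-4-[(triisopropylsilyl)oxy]benzaldehyde
Conditions: MOMCl (2 equiv), i-Pr2NEt (3 equiv), CH2Cl2, 0 to 40 °C
Reagents that add atoms: chloromethyl methyl ether, COCCl
Why: Acetal protection of the remaining phenol gives a group that cannot migrate to the neighbouring oxygen freed in step 10 and is orthogonal to the silyl ethers.

Step 10
Reactants: 14 2-(methoxymethoxy)-4-[(triisopropylsilyl)oxy]benzaldehyde
Product: 16 2-(methoxymethoxy)-4-[(triisopropylsilyl)oxy]phenol, via aryl formate 15 (not isolated)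
Conditions: mCPBA (1.3 equiv), CH2Cl2, 0 °C to rt; aq. NaHCO3 wash; then K2CO3 (cat.), MeOH, 0 °C, 15 min
Reagents that add atoms: 3-chloroperoxybenzoic acid, OOC(=O)c1cccc(Cl)c1
Why: Dakin-type Baeyer–Villiger oxidation, in which the ortho and para oxygen donors favour aryl migration to the formate, and brief carbonate-catalysed methanolysis of the formate should leave the silyl ether intact.

Step 11
Reactants: 16 2-(methoxymethoxy)-4-[(triisopropylsilyl)oxy]phenol
Product: 17 2-(methoxymethoxy)-4-[(triisopropylsilyl)oxy]phenyl trifluoromethanesulfonate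
Conditions: Tf2O (1.2 equiv), pyridine (3 equiv), CH2Cl2, −20 to 0 °C
Reagents that add atoms: trifluoromethanesulfonic anhydride, O=S(=O)(OS(=O)(=O)C(F)(F)F)C(F)(F)F
Why: O-Sulfonylation of the phenol gives the aryl triflate whose non-coordinating leaving group is needed for a cationic arylpalladium species in the key step.

Step 12
Reactants: 18 tetravinylstannane
Product: 19 vinyllithium
Conditions: n-BuLi (hexanes), pentane, rt; solid filtered under argon, washed with pentane, dissolved in THF and titrated
Reagents that add atoms: n-butyllithium, [Li]CCCC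
Why: Tin–lithium exchange is driven by precipitation of vinyllithium from the hydrocarbon and gives a halide-free reagent.

Step 13
Reactants: 11 tert-butyldimethyl{[2,2-dimethyl-8-(3-methylbut-2-en-1-yl)-6-(4,4,5,5-tetramethyl-1,3,2-dioxaborolan-2-yl)-2H-chromen-7-yl]oxy}silane; 19 vinyllithium; 17 2-(methoxymethoxy)-4-[(triisopropylsilyl)oxy]phenyl trifluoromethanesulfonate
Product: 21 2-[(1R)-1-{7-[(tert-butyldimethylsilyl)oxy]-2,2-dimethyl-8-(3-methylbut-2-en-1-yl)-2H-chromen-6-yl}-2-{2-(methoxymethoxy)-4-[(triisopropylsilyl)oxy]phenyl}ethyl]-4,4,5,5-tetramethyl-1,3,2-dioxaborolane, via lithium aryl(vinyl)borate 20 (not isolated)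
Conditions: 11, 19 (1.0 equiv), THF, 0 °C to rt, 30 min; then 17 (1.1 equiv), Pd(OAc)2 (3 mol%), (Sp,S'p)-1,1'-bis[bis(4-methoxy-3,5-dimethylphenyl)phosphino]-2,2'-bis[(R)-α-(dimethylamino)benzyl]ferrocene (a Mandyphos ligand, 3.6 mol%), THF, 60 °C
Reagents that add atoms: none
Why: Oxidative addition of triflate 17 to zerovalent palladium (formed from Pd(OAc)2 and the bisphosphine) gives a cationic arylpalladium species that binds the vinyl group of ate complex 20; this triggers a 1,2-shift of the ring B aryl group from boron to the boron-bearing carbon anti to palladium (C3–C1' bond), and reductive elimination then joins ring A to the terminal carbon (C4–C4a bond). The closest known reaction type is the Pd-catalysed enantioselective conjunctive cross-coupling of vinylboron ate complexes with aryl triflates, which includes aryl migrating groups on pinacol boronates. No ring is closed. The C3 stereocenter is set by the chiral ferrocenyl bisphosphine, which selects the face of the coordinated alkenylborate during the metallate shift, and the ligand antipode is chosen for the R configuration. The step needs the conjunctive path to beat direct Suzuki–Miyaura transfer of vinyl or aryl from boron; this is secured by the wide-bite-angle ligand, the weakly coordinating triflate counter-ion, the halide-free vinyllithium and the four-coordinate pinacol ate complex, while the electron-rich alkenylborate should react with the cationic palladium far faster than the prenyl and chromene alkenes.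

Step 14
Reactants: 21 the (R)-secondary benzylic pinacol boronate of step 13
Product: 23 2-[(2R)-2-{7-[(tert-butyldimethylsilyl)oxy]-2,2-dimethyl-8-(3-methylbut-2-en-1-yl)-2H-chromen-6-yl}-3-{2-(methoxymethoxy)-4-[(triisopropylsilyl)oxy]phenyl}propyl]-4,4,5,5-tetramethyl-1,3,2-dioxaborolane, via lithium chloromethyl borate 22 (not isolated)
Conditions: BrCH2Cl (3 equiv), n-BuLi (2.5 equiv, added last), THF, −78 °C to rt
Reagents that add atoms: bromochloromethane, ClCBr
Why: Matteson homologation, in which chloromethyllithium made in situ adds to boron and the benzylic carbon migrates from boron to the CH2 carbon with loss of chloride and retention at C3, so C2 is installed without touching the stereocenter.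

Step 15
Reactants: 23 the homologated primary pinacol boronate of step 14
Product: 24 (2R)-2-{7-[(tert-butyldimethylsilyl)oxy]-2,2-dimethyl-8-(3-methylbut-2-en-1-yl)-2H-chromen-6-yl}-3-{2-(methoxymethoxy)-4-[(triisopropylsilyl)oxy]phenyl}propan-1-ol
Conditions: NaBO3·4H2O (5 equiv), THF/H2O (1:1), rt
Reagents that add atoms: sodium perborate tetrahydrate, [Na+].[Na+].O[B-]1(O)OO[B-](O)(O)OO1.O.O.O.O.O.O
Why: Perborate oxidation of the C–B bond (peroxide addition to boron and 1,2-shift of carbon to oxygen) gives the primary alcohol under conditions mild enough for the aryl silyl ethers and inert toward the alkenes.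

Step 16
Reactants: 24 the primary alcohol of step 15
Product: 25 2-[(2R)-2-{7-[(tert-butyldimethylsilyl)oxy]-2,2-dimethyl-8-(3-methylbut-2-en-1-yl)-2H-chromen-6-yl}-3-hydroxypropyl]-5-[(triisopropylsilyl)oxy]phenol
Conditions: p-TsOH·H2O (0.3 equiv), MeOH/THF (4:1), 35 °C
Reagents that add atoms: none
Why: Acid-catalysed acetal methanolysis should remove the aryl methoxymethyl ether while the aryl silyl ethers (one triisopropylsilyl, one doubly ortho-hindered tert-butyldimethylsilyl) persist, so that only the ring A phenol destined to become O1 is free.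

Step 17
Reactants: 25 the phenol alcohol of step 16
Product: 26 (3R)-3-{7-[(tert-butyldimethylsilyl)oxy]-2,2-dimethyl-8-(3-methylbut-2-en-1-yl)-2H-chromen-6-yl}-7-[(triisopropylsilyl)oxy]-3,4-dihydro-2H-chromene
Conditions: PPh3 (1.5 equiv), DIAD (1.5 equiv), THF (0.02 M), 0 °C to rt
Reagents that add atoms: none
Why: Intramolecular Mitsunobu etherification, in which the phenol displaces the activated primary alcohol (6-exo-tet) to close ring C at O1–C2; C3 is not involved, and the ring B oxygen that could close a five-membered ring is still silylated.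

Step 18
Reactants: 26 the bis-silyl isoflavan of step 17
Product: 27 (3R)-3-[7-hydroxy-2,2-dimethyl-8-(3-methylbut-2-en-1-yl)-2H-chromen-6-yl]-3,4-dihydro-2H-chromen-7-ol
Conditions: TBAF (3 equiv), AcOH (3 equiv), THF, 0 °C to rt
Reagents that add atoms: none
Why: Fluoride desilylation cleaves both aryl silyl ethers, and the acetic acid buffer avoids the free phenoxides and any acid that could cyclise the 2'-hydroxyl onto the prenyl group.

**Compound list**

1 | resorcinol (benzene-1,3-diol) | Oc1cccc(O)c1 | starting material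
2 | 1,3-bis(methoxymethoxy)benzene | COCOc1cccc(OCOC)c1 | intermediate
3 | 1-bromo-3-methylbut-2-ene (prenyl bromide) | CC(C)=CCBr | starting material
4 | 2-lithio-1,3-bis(methoxymethoxy)benzene | [Li]c1c(OCOC)cccc1OCOC | intermediate (not isolated)
5 | 1,3-bis(methoxymethoxy)-2-(3-methylbut-2-en-1-yl)benzene | COCOc1cccc(OCOC)c1CC=C(C)C | intermediate
6 | 2-(3-methylbut-2-en-1-yl)benzene-1,3-diol | CC(C)=CCc1c(O)cccc1O | intermediate
7 | 3-methylbut-2-enal | CC(C)=CC=O | starting material
8 | 2,2-dimethyl-8-(3-methylbut-2-en-1-yl)-2H-chromen-7-ol | CC(C)=CCc1c(O)ccc2c1OC(C)(C)C=C2 | intermediate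
9 | 6-bromo-2,2-dimethyl-8-(3-methylbut-2-en-1-yl)-2H-chromen-7-ol | CC(C)=CCc1c(O)c(Br)cc2c1OC(C)(C)C=C2 | intermediate
10 | tert-butyl{[6-bromo-2,2-dimethyl-8-(3-methylbut-2-en-1-yl)-2H-chromen-7-yl]oxy}dimethylsilane | CC(C)=CCc1c(O[Si](C)(C)C(C)(C)C)c(Br)cc2c1OC(C)(C)C=C2 | intermediate
11 | ring B pinacol boronate, tert-butyldimethyl{[2,2-dimethyl-8-(3-methylbut-2-en-1-yl)-6-(4,4,5,5-tetramethyl-1,3,2-dioxaborolan-2-yl)-2H-chromen-7-yl]oxy}silane | CC(C)=CCc1c(O[Si](C)(C)C(C)(C)C)c(B3OC(C)(C)C(C)(C)O3)cc2c1OC(C)(C)C=C2 | intermediate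
12 | 2,4-dihydroxybenzaldehyde | O=Cc1ccc(O)cc1O | starting material
13 | 2-hydroxy-4-[(triisopropylsilyl)oxy]benzaldehyde | O=Cc1ccc(O[Si](C(C)C)(C(C)C)C(C)C)cc1O | intermediate
14 | 2-(methoxymethoxy)-4-[(triisopropylsilyl)oxy]benzaldehyde | COCOc1cc(O[Si](C(C)C)(C(C)C)C(C)C)ccc1C=O | intermediate
15 | 2-(methoxymethoxy)-4-[(triisopropylsilyl)oxy]phenyl formate | COCOc1cc(O[Si](C(C)C)(C(C)C)C(C)C)ccc1OC=O | intermediate (not isolated)
16 | 2-(methoxymethoxy)-4-[(triisopropylsilyl)oxy]phenol | COCOc1cc(O[Si](C(C)C)(C(C)C)C(C)C)ccc1O | intermediate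
17 | ring A triflate, 2-(methoxymethoxy)-4-[(triisopropylsilyl)oxy]phenyl trifluoromethanesulfonate | COCOc1cc(O[Si](C(C)C)(C(C)C)C(C)C)ccc1OS(=O)(=O)C(F)(F)F | intermediate
18 | tetravinylstannane | C=C[Sn](C=C)(C=C)C=C | starting material
19 | vinyllithium | [Li]C=C | intermediate
20 | lithium aryl(vinyl)pinacolatoborate from 11 and 19 | CC(C)=CCc1c(O[Si](C)(C)C(C)(C)C)c([B-]3(C=C)OC(C)(C)C(C)(C)O3)cc2c1OC(C)(C)C=C2.[Li+] | intermediate (not isolated)
21 | (R)-secondary benzylic pinacol boronate, ring B and boron on C3, ring A on C4 | CC(C)=CCc1c(O[Si](C)(C)C(C)(C)C)c([C@@H](Cc3ccc(O[Si](C(C)C)(C(C)C)C(C)C)cc3OCOC)B3OC(C)(C)C(C)(C)O3)cc2c1OC(C)(C)C=C2 | intermediate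
22 | lithium (chloromethyl)borate of 21, (R) | CC(C)=CCc1c(O[Si](C)(C)C(C)(C)C)c([C@@H](Cc3ccc(O[Si](C(C)C)(C(C)C)C(C)C)cc3OCOC)[B-]3(CCl)OC(C)(C)C(C)(C)O3)cc2c1OC(C)(C)C=C2.[Li+] | intermediate (not isolated)
23 | (R)-homologated primary pinacol boronate (C2 as CH2–B) | CC(C)=CCc1c(O[Si](C)(C)C(C)(C)C)c([C@@H](Cc3ccc(O[Si](C(C)C)(C(C)C)C(C)C)cc3OCOC)CB3OC(C)(C)C(C)(C)O3)cc2c1OC(C)(C)C=C2 | intermediate
24 | (2R)-2-(ring B)-3-(ring A)propan-1-ol, methoxymethyl and both silyl ethers in place | CC(C)=CCc1c(O[Si](C)(C)C(C)(C)C)c([C@@H](Cc3ccc(O[Si](C(C)C)(C(C)C)C(C)C)cc3OCOC)CO)cc2c1OC(C)(C)C=C2 | intermediate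
25 | (R)-phenol alcohol, ring A hydroxyl for O1 free | CC(C)=CCc1c(O[Si](C)(C)C(C)(C)C)c([C@@H](Cc3ccc(O[Si](C(C)C)(C(C)C)C(C)C)cc3O)CO)cc2c1OC(C)(C)C=C2 | intermediate
26 | (3R)-bis-silyl isoflavan | CC(C)=CCc1c(O[Si](C)(C)C(C)(C)C)c([C@@H]2COc3cc(O[Si](C(C)C)(C(C)C)C(C)C)ccc3C2)cc2c1OC(C)(C)C=C2 | intermediate
27 | (3R)-3-[7-hydroxy-2,2-dimethyl-8-(3-methylbut-2-en-1-yl)-2H-chromen-6-yl]-3,4-dihydro-2H-chromen-7-ol | CC(C)=CCc1c(O)c([C@@H]2COc3cc(O)ccc3C2)cc2c1OC(C)(C)C=C2 | target

**Totals**
Total step count: 18. Longest linear sequence: 13 steps (steps 1–7, 13, 14–18).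

**Steps most likely to fail**

1. Step 13. Both aryl partners carry an ortho oxygen substituent, and the silyl ether next to boron is bulky. The metallate shift may therefore become slow, so that direct Suzuki–Miyaura transfer of vinyl or aryl from the ate complex, or protodeboronation, takes over; the facial selectivity may also be insufficient. The fallback sets C3 by an Evans alkylation. It sets out from aryl bromide 10 and aldehyde 14 and comes back to the route at alcohol 24, so that steps 7 and 10–15 are not needed. Aldehyde 14 is reduced (NaBH4, MeOH, 0 °C) to {2-(methoxymethoxy)-4-[(triisopropylsilyl)oxy]phenyl}methanol F1, which is converted (PPh3, CBr4, CH2Cl2, 0 °C) into the benzyl bromide F2 and used at once. Bromide 10 is coupled with commercial 2-tert-butoxy-2-oxoethylzinc bromide (Pd(dba)2, P(t-Bu)3, THF, rt) to the tert-butyl arylacetate F3. TMSOTf and 2,6-lutidine (CH2Cl2, 0 °C) give the trimethylsilyl ester F4, hydrolysed on aqueous work-up to the arylacetic acid F5. The acid is joined to (4R)-4-benzyl-1,3-oxazolidin-2-one (PivCl, Et3N, LiCl, THF) to give the acyl oxazolidinone F6. NaHMDS (THF, −78 °C) forms the Z sodium enolate F7, which is alkylated by F2 on the face away from the benzyl group to the (2R)-imide F8. LiBH4 (THF, MeOH, 0 °C) removes the auxiliary and gives 24.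

2. Step 5. Bromonium formation at the prenyl or chromene alkene, with bromoetherification by the neighbouring phenol, may compete with ring substitution. The fallback puts the halogen on before any alkene is present. It sets out from 2 and comes back at 9, replacing steps 2–5. Compound 2 is brominated (NBS, MeCN, 0 °C) to 1-bromo-2,4-bis(methoxymethoxy)benzene F9. LDA (THF, −78 °C) removes the proton between the two acetal oxygens to give [3-bromo-2,6-bis(methoxymethoxy)phenyl]lithium F10, which is alkylated with 3 to 1-bromo-2,4-bis(methoxymethoxy)-3-(3-methylbut-2-en-1-yl)benzene F11. Methanolysis as in step 3 gives 4-bromo-2-(3-methylbut-2-en-1-yl)benzene-1,3-diol F12. Annulation with 7 under the conditions of step 4 can occur only at the single free position ortho to a hydroxyl and gives 9.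

3. Step 4. The product keeps a free hydroxyl with a free ortho position, so a second annulation to a pyranochromene, and self-condensation of the enal, may erode the mono-annulation. The fallback builds the pyran ring stepwise. It sets out from 6 and comes back at 8. Mono-O-alkylation of 6 with 3-chloro-3-methylbut-1-yne (DBU, CuCl2 (1 mol%), MeCN, 0 °C) gives 3-[(2-methylbut-3-yn-2-yl)oxy]-2-(3-methylbut-2-en-1-yl)phenol F13. Heating (o-xylene, 140 °C) brings about the aryl propargyl ether Claisen rearrangement to the free ortho position, followed by a 1,5-hydrogen shift and oxa-6π-electrocyclisation, to give 8.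

**Further compounds**

F1 | step 13 | {2-(methoxymethoxy)-4-[(triisopropylsilyl)oxy]phenyl}methanol | COCOc1cc(O[Si](C(C)C)(C(C)C)C(C)C)ccc1CO
F2 | step 13 | [4-(bromomethyl)-3-(methoxymethoxy)phenoxy]tri(propan-2-yl)silane | COCOc1cc(O[Si](C(C)C)(C(C)C)C(C)C)ccc1CBr
F3 | step 13 | tert-butyl 2-{7-[(tert-butyldimethylsilyl)oxy]-2,2-dimethyl-8-(3-methylbut-2-en-1-yl)-2H-chromen-6-yl}acetate | CC(C)=CCc1c(O[Si](C)(C)C(C)(C)C)c(CC(=O)OC(C)(C)C)cc2c1OC(C)(C)C=C2
F4 | step 13 | trimethylsilyl 2-{7-[(tert-butyldimethylsilyl)oxy]-2,2-dimethyl-8-(3-methylbut-2-en-1-yl)-2H-chromen-6-yl}acetate | CC(C)=CCc1c(O[Si](C)(C)C(C)(C)C)c(CC(=O)O[Si](C)(C)C)cc2c1OC(C)(C)C=C2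
F5 | step 13 | 2-{7-[(tert-butyldimethylsilyl)oxy]-2,2-dimethyl-8-(3-methylbut-2-en-1-yl)-2H-chromen-6-yl}acetic acid | CC(C)=CCc1c(O[Si](C)(C)C(C)(C)C)c(CC(=O)O)cc2c1OC(C)(C)C=C2
F6 | step 13 | (4R)-4-benzyl-3-(2-{7-[(tert-butyldimethylsilyl)oxy]-2,2-dimethyl-8-(3-methylbut-2-en-1-yl)-2H-chromen-6-yl}acetyl)-1,3-oxazolidin-2-one | CC(C)=CCc1c(O[Si](C)(C)C(C)(C)C)c(CC(=O)N3C(=O)OC[C@H]3Cc3ccccc3)cc2c1OC(C)(C)C=C2
F7 | step 13 | sodium (Z)-enolate of F6 | [Na+].[O-]/C(=C\c1cc2C=CC(C)(C)Oc2c(CC=C(C)C)c1O[Si](C)(C)C(C)(C)C)N1C(=O)OC[C@H]1Cc1ccccc1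
F8 | step 13 | (4R)-4-benzyl-3-[(2R)-2-{7-[(tert-butyldimethylsilyl)oxy]-2,2-dimethyl-8-(3-methylbut-2-en-1-yl)-2H-chromen-6-yl}-3-{2-(methoxymethoxy)-4-[(triisopropylsilyl)oxy]phenyl}propanoyl]-1,3-oxazolidin-2-one | CC(C)=CCc1c(O[Si](C)(C)C(C)(C)C)c([C@@H](Cc3ccc(O[Si](C(C)C)(C(C)C)C(C)C)cc3OCOC)C(=O)N3C(=O)OC[C@H]3Cc3ccccc3)cc2c1OC(C)(C)C=C2
F9 | step 5 | 1-bromo-2,4-bis(methoxymethoxy)benzene | COCOc1ccc(Br)c(OCOC)c1
F10 | step 5 | [3-bromo-2,6-bis(methoxymethoxy)phenyl]lithium | [Li]c1c(OCOC)ccc(Br)c1OCOC
F11 | step 5 | 1-bromo-2,4-bis(methoxymethoxy)-3-(3-methylbut-2-en-1-yl)benzene | COCOc1ccc(Br)c(OCOC)c1CC=C(C)C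
F12 | step 5 | 4-bromo-2-(3-methylbut-2-en-1-yl)benzene-1,3-diol | CC(C)=CCc1c(O)ccc(Br)c1O
F13 | step 4 | 3-[(2-methylbut-3-yn-2-yl)oxy]-2-(3-methylbut-2-en-1-yl)phenol | CC(C)=CCc1c(O)cccc1OC(C)(C)C#C
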